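**Retrosynthetic overview**

1. The last step removes the two B-ring MOM ethers from the (2S)-5,7-dihydroxy-3′,4′-bis(methoxymethoxy)-6,5′-diprenylflavanone.
2. Key disconnection: the C4a–C5 bond of ring A. Ring A (C4a, C5, C6, C7, C8, C8a) is a phloroglucinol with alternating oxygens on C5, C7 and C8a, so it maps onto a CH2–CO–CH(prenyl)–CO2Me chain on C6 of a (2S)-2-aryl-2,3-dihydro-4H-pyran-4-one (pyranone C5 becomes C4a, C6 becomes C8a, the ester carbon becomes C5, the prenyl-bearing carbon becomes C6). A Claisen cyclisation with aromatisation closes it.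
3. The chain is attached by γ-acylation of the lithium dienolate of the 6-methyl dihydropyranone with methyl prenylmalonyl chloride, made from dimethyl malonate and prenyl bromide.
4. The dihydropyranone (ring C, with the only stereocentre, C2) comes from a Ti/(S)-BINOL-catalysed vinylogous Mukaiyama aldol of 3,4-bis(methoxymethoxy)-5-prenylbenzaldehyde with the bis-silyl dienol ether of pentane-2,4-dione, followed by cyclodehydration. The aldehyde comes from 3-bromo-4,5-dihydroxybenzaldehyde by MOM protection and Stille prenylation.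
5. Ring order: B (bought), C (step 4), A (step 9).

Key step: step 9

Remark on the chemistry: the malonyl α-carbon of the Claisen precursor is epimerisable and ends as aromatic C6, so racemic malonyl building blocks are used and that compound is carried as an epimer mixture; the bromo aldehyde and the prenylstannane are taken as purchased.

**Route**

Step 1
Reactants: 1 3-bromo-4,5-dihydroxybenzaldehyde
Product: 2 3-bromo-4,5-bis(methoxymethoxy)benzaldehyde
Conditions: MOMCl (3 equiv), i-Pr2NEt (4 equiv), CH2Cl2, 0 °C → rt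
Reagents that add atoms: chloromethyl methyl ether (MOMCl), COCCl
Why: Williamson-type O-alkylation of both catechol hydroxyls with the reactive α-chloro ether should give the bis-acetal, which is stable to the bases and organometallic reagents used later.

Step 2
Reactants: 2 3-bromo-4,5-bis(methoxymethoxy)benzaldehyde; 3 tributyl(3-methylbut-2-en-1-yl)stannane
Product: 4 3,4-bis(methoxymethoxy)-5-(3-methylbut-2-en-1-yl)benzaldehyde
Conditions: Pd(PPh3)4 (5 mol %), DMF, 90 °C
Reagents that add atoms: none
Why: Stille cross-coupling of the electron-poor aryl bromide with the allylic stannane should deliver the linear prenyl arene by reductive elimination at the less substituted allyl terminus, and the aldehyde and MOM ethers are inert to Pd(0).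

Step 3
Reactants: 5 pentane-2,4-dione
Product: 6 (3Z)-2,4-bis(trimethylsilyloxy)penta-1,3-diene
Conditions: TMSOTf (2.2 equiv), Et3N (2.5 equiv), Et2O, 0 °C → rt
Reagents that add atoms: trimethylsilyl trifluoromethanesulfonate (TMSOTf), C[Si](C)(C)OS(=O)(=O)C(F)(F)F
Why: Double soft enolisation and O-silylation of the 1,3-diketone should give the 1,3-bis(silyl enol ether), the second silylation taking place at a terminal methyl group.

Step 4
Reactants: 4 3,4-bis(methoxymethoxy)-5-(3-methylbut-2-en-1-yl)benzaldehyde; 6 (3Z)-2,4-bis(trimethylsilyloxy)penta-1,3-diene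
Product: 8 (2S)-2-[3,4-bis(methoxymethoxy)-5-(3-methylbut-2-en-1-yl)phenyl]-6-methyl-2,3-dihydro-4H-pyran-4-one, via hydroxy diketone 7 (not isolated)
Conditions: Ti(Oi-Pr)4 (10 mol %), (S)-BINOL (10 mol %), 4 Å MS, THF, −20 °C → rt; then TFA (0.3 equiv), CH2Cl2, 0 °C
Reagents that add atoms: none
Why: A Ti(IV)–BINOL-catalysed vinylogous Mukaiyama aldol addition (a formal hetero-Diels–Alder reaction) should join the CH2 terminus of the diene to the aldehyde, the (S)-BINOL complex being expected to direct attack to the Si face and so set C2 as (S), after which acid removes the silyl groups and the δ-hydroxy β-diketone closes by hemiketalisation and dehydration.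

Step 5
Reactants: 9 dimethyl malonate; 10 1-bromo-3-methylbut-2-ene (prenyl bromide)
Product: 11 dimethyl 2-(3-methylbut-2-en-1-yl)propanedioate
Conditions: NaH (1.0 equiv), 9 (2 equiv), THF, 0 °C; then 10, rt
Reagents that add atoms: none
Why: Malonic ester alkylation (SN2 at the primary allylic bromide) should give the mono-prenyl malonate, the excess of malonate holding back dialkylation.

Step 6
Reactants: 11 dimethyl 2-(3-methylbut-2-en-1-yl)propanedioate
Product: 12 2-(methoxycarbonyl)-5-methylhex-4-enoic acid (racemic)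
Conditions: KOH (1.0 equiv), MeOH, 0 °C → rt; then 1 M HCl
Reagents that add atoms: potassium hydroxide, [K+].[OH-]
Why: Mono-saponification of a malonic diester stops after one ester because the carboxylate formed deactivates the second ester towards hydroxide.

Step 7
Reactants: 12 2-(methoxycarbonyl)-5-methylhex-4-enoic acid (racemic)
Product: 13 methyl 2-(chlorocarbonyl)-5-methylhex-4-enoate (racemic)
Conditions: (COCl)2 (1.2 equiv), DMF (cat.), CH2Cl2, 0 °C → rt; used crude
Reagents that add atoms: oxalyl chloride, O=C(Cl)C(=O)Cl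
Why: Vilsmeier-type activation of the acid with oxalyl chloride and catalytic DMF should give the malonyl half-ester chloride under conditions that leave the trisubstituted alkene alone.

Step 8
Reactants: 8 (2S)-2-[3,4-bis(methoxymethoxy)-5-(3-methylbut-2-en-1-yl)phenyl]-6-methyl-2,3-dihydro-4H-pyran-4-one; 13 methyl 2-(chlorocarbonyl)-5-methylhex-4-enoate (racemic)
Product: 14 methyl 4-{(2S)-2-[3,4-bis(methoxymethoxy)-5-(3-methylbut-2-en-1-yl)phenyl]-4-oxo-3,4-dihydro-2H-pyran-6-yl}-2-(3-methylbut-2-en-1-yl)-3-oxobutanoate (epimer mixture at C2 of the butanoate)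
Conditions: LiHMDS (2.1 equiv), THF, −78 °C; then 13 (1.1 equiv), −78 → −40 °C; AcOH
Reagents that add atoms: none
Why: Kinetic deprotonation of the C6 methyl group should give the extended lithium dienolate, which is C-acylated at its γ-carbon by the acid chloride (vinylogous Claisen acylation), the second equivalent of base taking up the acidic proton of the product, while C3 and hence the C2 centre stay untouched at −78 °C.

Step 9
Reactants: 14 methyl 4-{(2S)-2-[3,4-bis(methoxymethoxy)-5-(3-methylbut-2-en-1-yl)phenyl]-4-oxo-3,4-dihydro-2H-pyran-6-yl}-2-(3-methylbut-2-en-1-yl)-3-oxobutanoate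
Product: 15 (2S)-2-[3,4-bis(methoxymethoxy)-5-(3-methylbut-2-en-1-yl)phenyl]-5,7-dihydroxy-6-(3-methylbut-2-en-1-yl)-2,3-dihydro-4H-chromen-4-one
Conditions: DBU (2.5 equiv), MeCN, 0 → 45 °C; then AcOH
Reagents that add atoms: none
Why: Proposed new method: DBU removes a proton from the C6–CH2 group of 14, which is activated by the side-chain ketone and vinylogously by the ring C4 carbonyl, to give an extended dienolate whose α-carbon (pyranone C5) adds to the methyl ester carbonyl; loss of methoxide and enolisation of the resulting cyclohexenetrione tautomer should give the aromatic 5,7-dihydroxy-6-prenyl ring A irreversibly. The closest known reaction types are the biomimetic Claisen cyclisation of 3,5,7-triketo esters to acylphloroglucinols and the Lacey–Dieckmann cyclisation of doubly stabilised enolates onto methyl esters, neither of which has been run on a chain masked as a dihydropyranone. The new six-membered carbocycle closes in a 6-(enolexo)-exo-trig mode through the C4a–C5 bond. No stereocentre is created: the epimeric side-chain carbon becomes aromatic C6 and C2 is a spectator. Regiochemistry is fixed by connectivity, because only pyranone C5 can reach the ester through a six-membered transition state and the prenyl group sits on the carbon between the two future C–OH carbons, while the alternative aldol closure onto C4 would give a bridged adduct that cannot aromatise and reverts. The step needs the C2–O1 bond to survive, which the mild amidine base should secure, since the C3 protons are far less acidic than the two doubly activated sites and the anionic substrate and product resist the second deprotonation that would start an E1cB ring opening.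

Step 10
Reactants: 15 (2S)-2-[3,4-bis(methoxymethoxy)-5-(3-methylbut-2-en-1-yl)phenyl]-5,7-dihydroxy-6-(3-methylbut-2-en-1-yl)-2,3-dihydro-4H-chromen-4-one
Product: 16 (2S)-2-[3,4-dihydroxy-5-(3-methylbut-2-en-1-yl)phenyl]-5,7-dihydroxy-6-(3-methylbut-2-en-1-yl)-2,3-dihydro-4H-chromen-4-one
Conditions: HCl in MeOH (about 1 M), rt → 40 °C
Reagents that add atoms: none
Why: Acid-catalysed acetal exchange with methanol cleaves both aryl MOM ethers, and the dilute acid and low temperature are chosen so that the prenyl groups next to the freed phenols do not cyclise to chromans and C2 does not ionise.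

**Compound list**

1 | 3-bromo-4,5-dihydroxybenzaldehyde | O=Cc1cc(O)c(O)c(Br)c1 | starting material
2 | 3-bromo-4,5-bis(methoxymethoxy)benzaldehyde | COCOc1cc(C=O)cc(Br)c1OCOC | intermediate
3 | tributyl(3-methylbut-2-en-1-yl)stannane | CCCC[Sn](CCCC)(CCCC)CC=C(C)C | starting material
4 | 3,4-bis(methoxymethoxy)-5-(3-methylbut-2-en-1-yl)benzaldehyde | CC(C)=CCc1cc(C=O)cc(OCOC)c1OCOC | intermediate
5 | pentane-2,4-dione | CC(=O)CC(C)=O | starting material
6 | (3Z)-2,4-bis(trimethylsilyloxy)penta-1,3-diene | C=C(O[Si](C)(C)C)/C=C(\O[Si](C)(C)C)C | intermediate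
7 | (6S)-6-[3,4-bis(methoxymethoxy)-5-(3-methylbut-2-en-1-yl)phenyl]-6-hydroxyhexane-2,4-dione (not isolated) | CC(C)=CCc1cc([C@@H](O)CC(=O)CC(C)=O)cc(OCOC)c1OCOC | intermediate
8 | (2S)-2-[3,4-bis(methoxymethoxy)-5-(3-methylbut-2-en-1-yl)phenyl]-6-methyl-2,3-dihydro-4H-pyran-4-one | CC(C)=CCc1cc([C@@H]2CC(=O)C=C(C)O2)cc(OCOC)c1OCOC | intermediate
9 | dimethyl malonate | COC(=O)CC(=O)OC | starting material
10 | 1-bromo-3-methylbut-2-ene (prenyl bromide) | CC(C)=CCBr | starting material
11 | dimethyl 2-(3-methylbut-2-en-1-yl)propanedioate | COC(=O)C(CC=C(C)C)C(=O)OC | intermediate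
12 | 2-(methoxycarbonyl)-5-methylhex-4-enoic acid (racemic) | COC(=O)C(CC=C(C)C)C(=O)O | intermediate
13 | methyl 2-(chlorocarbonyl)-5-methylhex-4-enoate (racemic) | COC(=O)C(CC=C(C)C)C(Cl)=O | intermediate
14 | methyl 4-{(2S)-2-[3,4-bis(methoxymethoxy)-5-(3-methylbut-2-en-1-yl)phenyl]-4-oxo-3,4-dihydro-2H-pyran-6-yl}-2-(3-methylbut-2-en-1-yl)-3-oxobutanoate (epimers at the malonyl carbon) | CC(C)=CCc1cc([C@@H]2CC(=O)C=C(CC(=O)C(CC=C(C)C)C(=O)OC)O2)cc(OCOC)c1OCOC | intermediate
15 | (2S)-2-[3,4-bis(methoxymethoxy)-5-(3-methylbut-2-en-1-yl)phenyl]-5,7-dihydroxy-6-(3-methylbut-2-en-1-yl)-2,3-dihydro-4H-chromen-4-one | CC(C)=CCc1cc([C@@H]2CC(=O)c3c(cc(O)c(CC=C(C)C)c3O)O2)cc(OCOC)c1OCOC | intermediate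
16 | (2S)-2-[3,4-dihydroxy-5-(3-methylbut-2-en-1-yl)phenyl]-5,7-dihydroxy-6-(3-methylbut-2-en-1-yl)-2,3-dihydro-4H-chromen-4-one | CC(C)=CCc1cc([C@@H]2CC(=O)c3c(cc(O)c(CC=C(C)C)c3O)O2)cc(O)c1O | target

Total step count: 10
Longest linear sequence: 6 steps (steps 1, 2, 4, 8, 9, 10)

**Steps most likely to fail**

1. Step 9 (proposed new method). Two processes may defeat it. The base may sit mainly on the malonyl carbon, so that the ester becomes part of an enolate and no longer accepts the C5 nucleophile. Prolonged base treatment may also enolise C3 and open the C2–O1 bond by E1cB, which erodes the configuration at C2 and leads on to chalcone-type material.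
Fallback (known chemistry, ring A brought in preformed; it sets out from aldehyde 4 and comes back to the route at 16): 1-(2,4,6-trihydroxyphenyl)ethanone is C-prenylated with prenyl bromide 10 (DBU, THF) to 1-[2,4,6-trihydroxy-3-(3-methylbut-2-en-1-yl)phenyl]ethan-1-one F1. Bis-MOM protection (MOMCl, i-Pr2NEt) and chromatographic separation from the 2-hydroxy regioisomer should give 1-[6-hydroxy-2,4-bis(methoxymethoxy)-3-(3-methylbut-2-en-1-yl)phenyl]ethan-1-one F2, in which the free hydroxyl is the one remote from the prenyl group. Claisen–Schmidt condensation of F2 with 4 (KOH, EtOH) gives (2E)-3-[3,4-bis(methoxymethoxy)-5-(3-methylbut-2-en-1-yl)phenyl]-1-[6-hydroxy-2,4-bis(methoxymethoxy)-3-(3-methylbut-2-en-1-yl)phenyl]prop-2-en-1-one F3. Oxa-Michael ring closure (NaOAc, EtOH, reflux) gives racemic 5,7-bis(methoxymethoxy)-2-[3,4-bis(methoxymethoxy)-5-(3-methylbut-2-en-1-yl)phenyl]-6-(3-methylbut-2-en-1-yl)-2,3-dihydro-4H-chromen-4-one F4. Methanolic HCl gives racemic 2-[3,4-dihydroxy-5-(3-methylbut-2-en-1-yl)phenyl]-5,7-dihydroxy-6-(3-methylbut-2-en-1-yl)-2,3-dihydro-4H-chromen-4-one F5, and preparative HPLC on a chiral stationary phase delivers 16. This fallback gives up the built-in regiocontrol and the early stereocentre: its regiochemistry rests on the separation at F2 and its enantiopurity on the final resolution.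

2. Step 8. The dienolate may be acylated on oxygen instead of on the γ-carbon. Deprotonation may occur at C3 instead of at the methyl group, and the resulting enolate would open the ring with loss of the C2 centre. The acid chloride may be turned into a ketene by the base and consumed by self-condensation.
Fallback (it sets out from 8 and 12 and comes back at 14): the same dienolate of 8 is trapped with CO2 to give {(2S)-2-[3,4-bis(methoxymethoxy)-5-(3-methylbut-2-en-1-yl)phenyl]-4-oxo-3,4-dihydro-2H-pyran-6-yl}acetic acid F6. Carbonyldiimidazole turns F6 into (2S)-2-[3,4-bis(methoxymethoxy)-5-(3-methylbut-2-en-1-yl)phenyl]-6-[2-(1H-imidazol-1-yl)-2-oxoethyl]-2,3-dihydro-4H-pyran-4-one F7. In a Masamune–Brooks decarboxylative Claisen condensation, F7 is C-acylated by the magnesium enolate formed from half ester 12 (MgCl2, Et3N, MeCN). The adduct 4-{(2S)-2-[3,4-bis(methoxymethoxy)-5-(3-methylbut-2-en-1-yl)phenyl]-4-oxo-3,4-dihydro-2H-pyran-6-yl}-2-(methoxycarbonyl)-2-(3-methylbut-2-en-1-yl)-3-oxobutanoic acid F8 loses CO2 in the flask to give 14. This forms the CO–CH(prenyl) bond instead of the CH2–CO bond and needs no strong base in the presence of the malonyl unit.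

3. Step 4. Facial selectivity may be poor or turnover slow with this electron-rich aldehyde, and the acid used for cyclodehydration may start to remove a MOM group or ionise the benzylic C2–O bond. Should the sense of induction prove opposite, (R)-BINOL is used; that alone is not counted as a fallback.
Fallback (it sets out from 4 and 5 and comes back at 8): the dianion of pentane-2,4-dione 5 (NaH, then n-BuLi, THF, 0 °C) adds through its terminal carbon to 4 to give racemic 6-[3,4-bis(methoxymethoxy)-5-(3-methylbut-2-en-1-yl)phenyl]-6-hydroxyhexane-2,4-dione F9. Cyclodehydration with PPTS gives racemic 2-[3,4-bis(methoxymethoxy)-5-(3-methylbut-2-en-1-yl)phenyl]-6-methyl-2,3-dihydro-4H-pyran-4-one F10, and preparative chromatography on a chiral stationary phase gives the (S)-enantiomer 8. Here the stereocentre is secured by resolution of a simple early intermediate instead of by asymmetric catalysis.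

**Further compounds**

F1 | step 9 | 1-[2,4,6-trihydroxy-3-(3-methylbut-2-en-1-yl)phenyl]ethan-1-one | CC(=O)c1c(O)cc(O)c(CC=C(C)C)c1O
F2 | step 9 | 1-[6-hydroxy-2,4-bis(methoxymethoxy)-3-(3-methylbut-2-en-1-yl)phenyl]ethan-1-one | CC(=O)c1c(O)cc(OCOC)c(CC=C(C)C)c1OCOC
F3 | step 9 | (2E)-3-[3,4-bis(methoxymethoxy)-5-(3-methylbut-2-en-1-yl)phenyl]-1-[6-hydroxy-2,4-bis(methoxymethoxy)-3-(3-methylbut-2-en-1-yl)phenyl]prop-2-en-1-one | CC(C)=CCc1cc(/C=C/C(=O)c2c(O)cc(OCOC)c(CC=C(C)C)c2OCOC)cc(OCOC)c1OCOC
F4 | step 9 | racemic 5,7-bis(methoxymethoxy)-2-[3,4-bis(methoxymethoxy)-5-(3-methylbut-2-en-1-yl)phenyl]-6-(3-methylbut-2-en-1-yl)-2,3-dihydro-4H-chromen-4-one | CC(C)=CCc1cc(C2CC(=O)c3c(OCOC)c(CC=C(C)C)c(OCOC)cc3O2)cc(OCOC)c1OCOC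
F5 | step 9 | racemic 2-[3,4-dihydroxy-5-(3-methylbut-2-en-1-yl)phenyl]-5,7-dihydroxy-6-(3-methylbut-2-en-1-yl)-2,3-dihydro-4H-chromen-4-one | CC(C)=CCc1cc(C2CC(=O)c3c(O)c(CC=C(C)C)c(O)cc3O2)cc(O)c1O
F6 | step 8 | {(2S)-2-[3,4-bis(methoxymethoxy)-5-(3-methylbut-2-en-1-yl)phenyl]-4-oxo-3,4-dihydro-2H-pyran-6-yl}acetic acid | CC(C)=CCc1cc([C@@H]2CC(=O)C=C(CC(=O)O)O2)cc(OCOC)c1OCOC
F7 | step 8 | (2S)-2-[3,4-bis(methoxymethoxy)-5-(3-methylbut-2-en-1-yl)phenyl]-6-[2-(1H-imidazol-1-yl)-2-oxoethyl]-2,3-dihydro-4H-pyran-4-one | CC(C)=CCc1cc([C@@H]2CC(=O)C=C(CC(=O)n3ccnc3)O2)cc(OCOC)c1OCOC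
F8 | step 8 | 4-{(2S)-2-[3,4-bis(methoxymethoxy)-5-(3-methylbut-2-en-1-yl)phenyl]-4-oxo-3,4-dihydro-2H-pyran-6-yl}-2-(methoxycarbonyl)-2-(3-methylbut-2-en-1-yl)-3-oxobutanoic acid (not isolated) | CC(C)=CCc1cc([C@@H]2CC(=O)C=C(CC(=O)C(CC=C(C)C)(C(=O)O)C(=O)OC)O2)cc(OCOC)c1OCOC
F9 | step 4 | racemic 6-[3,4-bis(methoxymethoxy)-5-(3-methylbut-2-en-1-yl)phenyl]-6-hydroxyhexane-2,4-dione | CC(C)=CCc1cc(C(O)CC(=O)CC(C)=O)cc(OCOC)c1OCOC
F10 | step 4 | racemic 2-[3,4-bis(methoxymethoxy)-5-(3-methylbut-2-en-1-yl)phenyl]-6-methyl-2,3-dihydro-4H-pyran-4-one | CC(C)=CCc1cc(C2CC(=O)C=C(C)O2)cc(OCOC)c1OCOC
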